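The data stem from a simulated flask for an exercise; the scatter is artificial.

**The decision.** Decide first which one number you carry from the runs below to the flask asked about.

| setting | Thursday's | Monday's | flask |
|---|---|---|---|
| left-handed substrate | 20 mM | 20 mM | 20 mM |
| right-handed substrate | 20 mM | 20 mM | 20 mM |
| partner | 80 mM | 54 mM | 80.0 mM |
| precatalyst | 1.1 mM | 1.1 mM | 1.1 mM |
| added ligand | 0.64 mM | 0.64 mM | 0.64 mM |
| impurity | 0.34 mM | 0.34 mM | 0.34 mM |
| remark | the very flask that is asked about, followed so far | run made earlier |  |
| time |  |  | 3.0 min |

| run | time / s | left-handed substrate / % | right-handed substrate / % | left-handed product / % |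
|---|---|---|---|---|
| Thursday's | 10.0 | 35.1 | 39.0 | 16.3 |
| Thursday's | 12.0 | 32.6 | 38.6 | 17.5 |
| Thursday's | 15.0 | 29.7 | 36.9 | 19.8 |
| Monday's | 10.0 | 38.3 | 43.8 | 11.4 |
| Monday's | 20.0 | 31.4 | 38.2 | 18.6 |
| Monday's | 40.0 | 21.6 | 31.3 | 28.6 |
| Monday's | 50.0 | 19.1 | 28.6 | 30.6 |
| Monday's | 80.0 | 12.9 | 21.3 | 38.6 |
| Monday's | 90.0 | 10.9 | 19.2 | 39.0 |
| Monday's | 120 | 8.5 | 15.3 | 42.9 |

(scatter of a reading: 0.5 percentage points)

* part of the left-handed substrate and right-handed substrate charged together that has reacted at 3.0 min
* excess of left-handed product over right-handed product in the product at 3.0 min
* excess of right-handed substrate over left-handed substrate among what is left of the two at 3.0 min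

- partner is single-handed; left-handed substrate and right-handed substrate are mirror images of each other, charged as a racemate, each of them at the stated concentration
- the numbers in the tables scatter with a standard deviation of 0.5 percentage points
- an excess is below zero if the other one leads
- the handed part of partner does not stay in what it makes, so the products of the two hands are mirror images too

**Hand ratio.** Carry 1.71, read from Thursday's flask at 15.0 s, where left-handed substrate stands at 29.7% and right-handed substrate at 36.9%, each out of half the charge. It is the logarithm of the fraction of left-handed substrate left over the same logarithm for right-handed substrate, the selectivity factor. It tells you how many times faster the left hand goes. If both hands meet the same partner at first order, partner cancels, so Monday's flask, with less of it, can test the number.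

**The test.** In Monday's flask at 20.0 s, the left-handed 31.4% and the ratio give right-handed 38.1%; the reading is 38.2%. At 120 s they give 17.8%, but the reading is 15.3%, lower by 2.5 percentage points against a scatter of 0.5 points. In Monday's flask one number fits the reading at 20.0 s, then, and misses the one at 120 s. My own reckoning for 3.0 min is less right-handed substrate than the ratio gives.

**The forecast.** It gives c 96%, eP 1.9% and eS 45%, from 25% to 70%: "Selectivity therefore seems to fade".

**The flask.** It gives c 95.7%, eP 8.34%, above the forecast's range, and eS 32.0%.

    partner + left-handed substrate → left-handed product (k = 0.480 M⁻¹ s⁻¹)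
    partner + right-handed substrate → right-handed product (k = 0.280 M⁻¹ s⁻¹)
    left-handed substrate + racemization catalyst ⇌ right-handed substrate + racemization catalyst, rate k3*[racemization catalyst]*[left-handed substrate] forward; the back reaction follows from the equilibrium constant (k = 16.0 M⁻¹ s⁻¹)
    racemization catalyst + added ligand ⇌ idle complex, settled at all times (K = 2000 M⁻¹)
    racemization catalyst + impurity → spent catalyst (k = 47000 M⁻¹ s⁻¹)
    partner + precatalyst → racemization catalyst + spent reagent (k = 0.330 M⁻¹ s⁻¹)

**Two clocks.** Of its own charge, this flask keeps 2.9% left-handed substrate at 3.00 min; the ratio then gives 12.8% right-handed, and 5.7% stands. At 3.00 min the half-life of left-handed substrate in this flask is 0.59 min by the step with partner, shorter than the 1.8 min by the forward racemization step alone.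

**Second flask.** In the neighbour flask with 0.44 mM precatalyst, 1.5% of the left-handed charge left and the ratio give 8.58% of the right-handed charge. The computed neighbour flask keeps 7.9% of that charge, with eS 67.9%.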